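Slowness is what we must measure here: south-west and north-east carry the same charge and differ in time, 40 h against 12 h, and in Thursday's run the chains are still growing between 20.0 h and 50.0 h.

| setting | Thursday's | Monday's | Tuesday's | south-west | north-east |
|---|---|---|---|---|---|
| free monomer | 0.020 M | 0.020 M | 0.020 M | 0.020 M | 0.020 M |
| protic impurity | 0.50 mM | 2 mM | 1 mM | 1.00 mM | 1.00 mM |
| initiator | 100 µM | 100 µM | 200 µM | 100 µM | 100 µM |
| remark | run made earlier | run made earlier | run made earlier |  |  |
| time |  |  |  | 40 h | 12 h |

- Thursday's (time / h: monomer in chains / %, free monomer / %): 4.00: 12, 88; 8.00: 22, 76; 20.0: 45, 53; 50.0: 58, 43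
- Monday's (time / h: monomer in chains / %, free monomer / %): 6.00: 15, 75; 15.0: 33, 57; 30.0: 46, 44; 50.0: 50, 43
- Tuesday's (time / h: monomer in chains / %, free monomer / %): 12.0: 45, 50; 25.0: 54, 37; 40.0: 56, 40; 50.0: 57, 38

(scatter of a reading: 1.5 percentage points)

- which of the two ends with the longer chains by the average number of monomer units in a chain (chains begun, living or dead) ("neither" if they lie within 10%) (south-west / north-east / neither)
- average number of monomer units in a chain (chains begun, living or dead) at the end, south-west
- average number of monomer units in a chain (chains begun, living or dead) at the end, north-east

We assume that the chains close a constant fraction of their remaining distance to a ceiling each hour (pseudo-first-order), and take Thursday's last reading as a first ceiling. With 45% at 20.0 h, that gives 0.0748 h⁻¹. This leaves 2.38% of the distance open at 50.0 h, so going round once more lifts Thursday's ceiling to 59.4% and gives 0.0708 h⁻¹. This is the relaxation constant, the fraction of the remaining distance closed per hour at 100 µM of initiator, a reading with the scatter of the data.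

Monday's first reading falls short of the charge by 10.0%, and its impurity over its monomer is 10.0%, so we count one free monomer lost per impurity. Thursday's ceiling, corrected for that loss, becomes 56.9% for both new flasks. Tuesday's run, with twice Thursday's initiator, gives 0.130 h⁻¹ against that ceiling, which is twice our constant, so we scale it with initiator.

Guessing one chain per initiator charged, we reckon 107 units for south-west and 65.2 for north-east.

The forecast, a separate reckoning, names south-west as longer, with 105 against 60, and says of its rate: “It doubles with doubled initiator and ignores impurity, so active centres survive”.

The simulation gives south-west as longer, with 106 against 62.9.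

    protic impurity + free monomer → quenched substrate (k = 1380 M⁻¹ h⁻¹)
    free monomer + initiator → living end + monomer in chains (k = 25.1 M⁻¹ h⁻¹)
    monomer in chains + living end → free monomer + living end, rate k3*[living end] as long as [monomer in chains] is above zero (k = 6.50 h⁻¹)
    free monomer + living end → monomer in chains + living end, rate k4*[living end]*[free monomer] (k = 826 M⁻¹ h⁻¹)

North-east holds 31.2% in chains at 12.0 h; its level of 55.7% at 120 h, put through our constant, gives 31.9%. The neighbouring flask is north-east with 4.0 × 10⁻⁴ M of initiator. Our constant scaled by 4.00 gives 55.0% in chains and a length of 27.5. At 12.0 h that flask holds 53.4% in chains, with an average length of 27.4.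

Readings and results are simulated with constants of no real substance, noise included.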